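**Retrosynthetic overview**

1. Target ⇐ aromatic Claisen rearrangement of the O9-(1,1-dimethylallyl) ether of the C10-unsubstituted pterocarpan phenol; C10 is the only free position of ring D.
2. Pterocarpan ⇐ acid-induced O11–C11a closure of a (3R,4R)-isoflavan-4-ol, itself from asymmetric transfer hydrogenation with dynamic kinetic resolution of an isoflavone; isoflavone ⇐ Suzuki coupling (C6a–C6b) of a 3-iodochromone carrying the ring A pyran with a ring D chromenyl boronate.
3. Ring D chromene (5-triflyloxy-6,8-dialkoxy-2,2-dimethyl-2H-chromene) ⇐ key step: an aryne (C7≡C8) from a mirror-symmetric 2-silyl-1,3-phenylene bis(triflate) takes up the C=O of 3-methylbut-2-enal; the benzoxete formed (O, C4', C7, C8) is enlarged by the two alkene carbons to the 2H-pyran (4π ring opening, oxa-6π closure).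
4. Enabling feature: in ring D the pyran oxygen sits on C8 and the pyran carbon C4' on the neighbouring C7 (an ortho O/C pair, the footprint of a C=O on an aryne), and C7 is flanked by C6b, whose bond to C6a can be carried as a C–O triflate; ring D is then a symmetric 1,2,4,5-tetraoxygenated benzene (O on C6b, C8, C9, C10a) and the triflate beside the triple bond steers the oxygen to C8.
5. Order of ring formation: ring D pyran (step 6), pyranone ring B (step 11), dihydrofuran ring C (step 14); the benzene rings A and D and the ring A pyran skeleton are bought in.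

Key step: step 6

Remark: the stereodescriptors of the target SMILES correspond to the cis-fused (6aR,11aR)-pterocarpan; positions are numbered as in pterocarpan (ring D = C6b, C7, C8, C9, C10, C10a; the ring D pyran O1', C2', C3', C4' is fused at C7–C8 with O1' on C8).

**Route**

Step 1
Reactants: 1 4,6-diacetylresorcinol
Product: 2 1,1'-[4,6-bis(methoxymethoxy)-1,3-phenylene]di(ethan-1-one)
Conditions: NaH, MOMCl, DMF, 0 °C to rt
Reagents that add atoms: chloromethyl methyl ether, COCCl
Why: Williamson-type O-alkylation of the doubly deprotonated, chelated bis-phenol gives the bis(methoxymethyl) ether that masks the two oxygens destined to become O9 and O10a.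

Step 2
Reactants: 2 1,1'-[4,6-bis(methoxymethoxy)-1,3-phenylene]di(ethan-1-one)
Product: 4 4,6-bis(methoxymethoxy)benzene-1,3-diol, via diacetate 3 (not isolated)
Conditions: mCPBA, CH2Cl2, 0 °C to rt; then K2CO3 (cat.), MeOH, rt
Reagents that add atoms: 3-chloroperoxybenzoic acid, OOC(=O)c1cccc(Cl)c1
Why: In this double Baeyer–Villiger oxidation the aryl group, activated by ortho and para alkoxy groups, should migrate in preference to methyl at both ketones, and methanolysis of the two aryl acetates then frees the new phenols without touching the acetal ethers.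

Step 3
Reactants: 4 4,6-bis(methoxymethoxy)benzene-1,3-diol
Product: 5 2-bromo-4,6-bis(methoxymethoxy)benzene-1,3-diol
Conditions: NBS, i-Pr2NH (cat.), CH2Cl2, −78 to 0 °C
Reagents that add atoms: N-bromosuccinimide, BrN1C(=O)CCC1=O
Why: Amine-catalysed electrophilic aromatic bromination ortho to free phenol should place bromine on the carbon between the two hydroxy groups, which is more activated than the carbon between the two acetal ethers.

Step 4
Reactants: 5 2-bromo-4,6-bis(methoxymethoxy)benzene-1,3-diol
Product: 8 4,6-bis(methoxymethoxy)-2-(trimethylsilyl)benzene-1,3-diol, via bis(silyl ether) 6 (not isolated), via lithium phenolate 7 (not isolated)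
Conditions: HMDS, 80 °C, then evaporate; n-BuLi, THF, −78 °C to rt; aq. NH4Cl/MeOH
Reagents that add atoms: hexamethyldisilazane, C[Si](C)(C)N[Si](C)(C)C
Why: O-silylation, bromine–lithium exchange (faster than ortho-lithiation) and retro-Brook rearrangement (1,3 shift of silicon from O to C) should put the trimethylsilyl group on the carbon between the two oxygens, and the hydrolytic work-up removes the remaining O-silyl group.

Step 5
Reactants: 8 4,6-bis(methoxymethoxy)-2-(trimethylsilyl)benzene-1,3-diol
Product: 9 4,6-bis(methoxymethoxy)-2-(trimethylsilyl)-1,3-phenylene bis(trifluoromethanesulfonate)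
Conditions: Tf2O, pyridine, CH2Cl2, −78 to 0 °C
Reagents that add atoms: trifluoromethanesulfonic anhydride, O=S(=O)(OS(=O)(=O)C(F)(F)F)C(F)(F)F
Why: O-sulfonylation of both phenols should give the mirror-symmetric o-silylaryl bis(triflate), in which either triflate can serve as the leaving group of the aryne while the other remains as director and later coupling handle.

Step 6
Reactants: 9 4,6-bis(methoxymethoxy)-2-(trimethylsilyl)-1,3-phenylene bis(trifluoromethanesulfonate); 10 3-methylbut-2-enal
Product: 14 6,8-bis(methoxymethoxy)-2,2-dimethyl-2H-chromen-5-yl trifluoromethanesulfonate, via aryne 11 (not isolated), via benzoxete 12 (not isolated), via quinone methide 13 (not isolated)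
Conditions: CsF, 10 (excess), MeCN, rt
Reagents that add atoms: none
Why: Fluoride removes the silyl group and either of the two symmetry-equivalent triflates leaves, giving aryne 11 (C7≡C8 of ring D) flanked by the surviving triflate on C6b and an acetal ether on C9. The carbonyl oxygen of 10 adds to C8 and the aryl anion developing on C7 closes onto the oxocarbenium carbon (stepwise 2+2 cycloaddition, 4-exo-trig closure) to give benzoxete 12, whose four-membered ring already holds O, C8, C7 and the future C4' of the pyran. Conrotatory 4π ring opening of the oxete to the (Z)-o-quinone methide 13 and disrotatory oxa-6π electrocyclisation (O–C bond to the CMe2 terminus) then enlarge this ring by the two alkene carbons to the six-membered 2H-pyran, with rearomatisation as the driving force. The closest known reactions are the fluoride-induced synthesis of 2H-chromenes from arynes and α,β-unsaturated aldehydes and the 2+2 cycloadditions of 3-triflyloxyarynes with ketene acetals, in which the triflate survives. No stereocentre is formed; the step needs regioselectivity, which should be secured by the triflate, the stronger σ-acceptor of the two flanking groups, which places the developing negative charge on the carbon next to itself (the acetal ether on C10a, meta to C7, acts in the same sense). It also needs the anion to close faster than it expels triflate and the quinone methide to cyclise faster than it meets a second aryne, which the intramolecular collapse onto the oxocarbenium ion, the cis geometry of the dienone and the excess of 10 should favour.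

Step 7
Reactants: 14 6,8-bis(methoxymethoxy)-2,2-dimethyl-2H-chromen-5-yl trifluoromethanesulfonate
Product: 15 2-[6,8-bis(methoxymethoxy)-2,2-dimethyl-2H-chromen-5-yl]-4,4,5,5-tetramethyl-1,3,2-dioxaborolane
Conditions: B2pin2, Pd2(dba)3 (cat.), XPhos, KOAc, 1,4-dioxane, 100 °C
Reagents that add atoms: bis(pinacolato)diboron, CC1(C)OB(OC1(C)C)B1OC(C)(C)C(C)(C)O1
Why: Miyaura borylation (oxidative addition of zerovalent palladium into the aryl triflate, acetate-assisted transmetalation with the diboron, reductive elimination) should work on the doubly ortho-substituted triflate with the bulky biarylphosphine.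

Step 8
Reactants: 16 2,2-dimethylchroman-7-ol
Product: 17 1-(7-hydroxy-2,2-dimethylchroman-6-yl)ethan-1-one
Conditions: AcOH, BF3·OEt2, 90 °C; aq. NaOAc work-up
Reagents that add atoms: acetic acid, CC(=O)O
Why: Friedel–Crafts acylation should go to C6, ortho to the phenol and para to the ring oxygen, the less hindered of the two activated positions, which fixes the linear fusion of the ring A pyran.

Step 9
Reactants: 17 1-(7-hydroxy-2,2-dimethylchroman-6-yl)ethan-1-one
Product: 18 1-(7-hydroxy-2,2-dimethyl-2H-chromen-6-yl)ethan-1-one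
Conditions: DDQ, 1,4-dioxane, reflux
Reagents that add atoms: none
Why: Quinone dehydrogenation (hydride abstraction from benzylic C4 assisted by the para phenol oxygen, then loss of a proton from C3) should give the 2H-chromene.

Step 10
Reactants: 18 1-(7-hydroxy-2,2-dimethyl-2H-chromen-6-yl)ethan-1-one
Product: 19 (E)-3-(dimethylamino)-1-(7-hydroxy-2,2-dimethyl-2H-chromen-6-yl)prop-2-en-1-one
Conditions: Me2NCH(OMe)2, toluene, 100 °C
Reagents that add atoms: N,N-dimethylformamide dimethyl acetal, COC(OC)N(C)C
Why: Condensation of the methyl ketone with the amide acetal should give the (E)-enaminone and adds the carbon that becomes C6 of the pterocarpan.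

Step 11
Reactants: 19 (E)-3-(dimethylamino)-1-(7-hydroxy-2,2-dimethyl-2H-chromen-6-yl)prop-2-en-1-one
Product: 20 3-iodo-8,8-dimethyl-4H,8H-pyrano[3,2-g]chromen-4-one
Conditions: I2, CHCl3, rt
Reagents that add atoms: iodine, II
Why: Iodine-promoted cyclisation of the enaminone (α-iodination, 6-endo addition of the phenol to the iminium carbon, loss of dimethylamine) should close the pyranone ring and give the 3-iodochromone.

Step 12
Reactants: 15 2-[6,8-bis(methoxymethoxy)-2,2-dimethyl-2H-chromen-5-yl]-4,4,5,5-tetramethyl-1,3,2-dioxaborolane; 20 3-iodo-8,8-dimethyl-4H,8H-pyrano[3,2-g]chromen-4-one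
Product: 21 3-[6,8-bis(methoxymethoxy)-2,2-dimethyl-2H-chromen-5-yl]-8,8-dimethyl-4H,8H-pyrano[3,2-g]chromen-4-one
Conditions: Pd(OAc)2 (cat.), SPhos, K3PO4, toluene/H2O, 80 °C
Reagents that add atoms: none
Why: Suzuki–Miyaura coupling should form the future C6a–C6b bond, the electron-rich bulky phosphine serving the doubly ortho-substituted boronate and the phosphate base sparing the pyranone ring.

Step 13
Reactants: 21 3-[6,8-bis(methoxymethoxy)-2,2-dimethyl-2H-chromen-5-yl]-8,8-dimethyl-4H,8H-pyrano[3,2-g]chromen-4-one
Product: 23 (3R,4R)-3-[6,8-bis(methoxymethoxy)-2,2-dimethyl-2H-chromen-5-yl]-8,8-dimethyl-3,4-dihydro-2H,8H-pyrano[3,2-g]chromen-4-ol, via isoflavanone 22 (not isolated)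
Conditions: RuCl[(R,R)-TsDPEN](p-cymene) (cat.), HCO2H/Et3N, EtOAc, 40 °C
Reagents that add atoms: none
Why: In this Noyori-type asymmetric transfer hydrogenation with dynamic kinetic resolution, conjugate reduction gives isoflavanone 22, which racemises at C3 by enolisation under triethylamine while the (R,R)-catalyst, by analogy with aryl alkyl ketones, should reduce the 3R ketone faster and anti to the aryl group, so that C4 (R) is set by the catalyst and C3 (R) by the cis-selective reduction of the faster enantiomer.

Step 14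
Reactants: 23 (3R,4R)-3-[6,8-bis(methoxymethoxy)-2,2-dimethyl-2H-chromen-5-yl]-8,8-dimethyl-3,4-dihydro-2H,8H-pyrano[3,2-g]chromen-4-ol
Product: 25 (6aR,11aR)-pterocarpan phenol (target lacking the C10 prenyl group), via triol 24 (not isolated)
Conditions: HCl (cat.), MeOH/THF, 40 °C
Reagents that add atoms: none
Why: Acetal cleavage followed by acid-catalysed SN1 cyclodehydration should close the dihydrofuran ring (5-exo capture of the C4 cation, stabilised by the para oxygen of ring A, by the ortho phenol of ring D), and since only the cis-fused ring is feasible C11a (R) is set by C6a (R) while the second phenol, para to C6b, stays free.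

Step 15
Reactants: 25 (6aR,11aR)-pterocarpan phenol (target lacking the C10 prenyl group)
Product: 26 O9-(2-methylbut-3-yn-2-yl) ether of 25
Conditions: 3-chloro-3-methylbut-1-yne, DBU, CuCl2·2H2O (cat.), MeCN, 0 °C
Reagents that add atoms: 3-chloro-3-methylbut-1-yne, CC(C)(Cl)C#C
Why: Copper-catalysed propargylic substitution should O-alkylate the only phenol with the tertiary chloride under conditions mild enough for the benzylic aryl ether of the pterocarpan.

Step 16
Reactants: 26 O9-(2-methylbut-3-yn-2-yl) ether of 25
Product: 29 Lespecyrtin E4, via allyl ether 27 (not isolated), via dienone 28 (not isolated)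
Conditions: H2 (1 atm), Pd/CaCO3 poisoned with Pb(OAc)2, quinoline, EtOAc, rt; filter; toluene, 110 °C
Reagents that add atoms: none
Why: Semihydrogenation of the terminal alkyne should be much faster than reduction of the chromene double bonds, and the aromatic Claisen rearrangement of the resulting 1,1-dimethylallyl ether (3,3 shift with allyl inversion) should deliver the 3-methylbut-2-enyl group to C10, the only free ortho position, before dienone 28 tautomerises to the phenol.

**Compound list**

1 | 4,6-diacetylresorcinol | CC(=O)c1cc(C(C)=O)c(O)cc1O | starting material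
2 | 1,1'-[4,6-bis(methoxymethoxy)-1,3-phenylene]di(ethan-1-one) | CC(=O)c1cc(C(C)=O)c(OCOC)cc1OCOC | intermediate
3 | 4,6-bis(methoxymethoxy)-1,3-phenylene diacetate | CC(=O)Oc1cc(OC(C)=O)c(OCOC)cc1OCOC | intermediate
4 | 4,6-bis(methoxymethoxy)benzene-1,3-diol | Oc1cc(O)c(OCOC)cc1OCOC | intermediate
5 | 2-bromo-4,6-bis(methoxymethoxy)benzene-1,3-diol | Oc1c(Br)c(O)c(OCOC)cc1OCOC | intermediate
6 | 2-bromo-4,6-bis(methoxymethoxy)-1,3-bis(trimethylsilyloxy)benzene | C[Si](C)(C)Oc1c(Br)c(O[Si](C)(C)C)c(OCOC)cc1OCOC | intermediate
7 | lithium 4,6-bis(methoxymethoxy)-2-(trimethylsilyl)-3-(trimethylsilyloxy)phenolate | [Li+].[O-]c1c([Si](C)(C)C)c(O[Si](C)(C)C)c(OCOC)cc1OCOC | intermediate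
8 | 4,6-bis(methoxymethoxy)-2-(trimethylsilyl)benzene-1,3-diol | Oc1c([Si](C)(C)C)c(O)c(OCOC)cc1OCOC | intermediate
9 | 4,6-bis(methoxymethoxy)-2-(trimethylsilyl)-1,3-phenylene bis(trifluoromethanesulfonate) | COCOc1cc(OCOC)c(OS(=O)(=O)C(F)(F)F)c([Si](C)(C)C)c1OS(=O)(=O)C(F)(F)F | intermediate
10 | 3-methylbut-2-enal | CC(C)=CC=O | starting material
11 | 4,6-bis(methoxymethoxy)-3-(trifluoromethanesulfonyloxy)-1,2-didehydrobenzene (aryne) | COCOC1=CC(OCOC)=C(OS(=O)(=O)C(F)(F)F)C#C1 | intermediate
12 | 4,6-bis(methoxymethoxy)-2-(2-methylprop-1-en-1-yl)-2H-benzo[b]oxet-3-yl trifluoromethanesulfonate (racemic) | CC(C)=CC1Oc2c(OCOC)cc(OCOC)c(OS(=O)(=O)C(F)(F)F)c21 | intermediate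
13 | (Z)-2,4-bis(methoxymethoxy)-6-(3-methylbut-2-en-1-ylidene)-5-(trifluoromethanesulfonyloxy)cyclohexa-2,4-dien-1-one | CC(C)=C/C=C1\C(=O)C(OCOC)=CC(OCOC)=C1OS(=O)(=O)C(F)(F)F | intermediate
14 | 6,8-bis(methoxymethoxy)-2,2-dimethyl-2H-chromen-5-yl trifluoromethanesulfonate | CC1(C)C=Cc2c(O1)c(OCOC)cc(OCOC)c2OS(=O)(=O)C(F)(F)F | intermediate
15 | 2-[6,8-bis(methoxymethoxy)-2,2-dimethyl-2H-chromen-5-yl]-4,4,5,5-tetramethyl-1,3,2-dioxaborolane | CC1(C)C=Cc2c(O1)c(OCOC)cc(OCOC)c2B3OC(C)(C)C(C)(C)O3 | intermediate
16 | 2,2-dimethylchroman-7-ol | CC1(C)CCc2ccc(O)cc2O1 | starting material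
17 | 1-(7-hydroxy-2,2-dimethylchroman-6-yl)ethan-1-one | CC(=O)c1cc2CCC(C)(C)Oc2cc1O | intermediate
18 | 1-(7-hydroxy-2,2-dimethyl-2H-chromen-6-yl)ethan-1-one | CC(=O)c1cc2C=CC(C)(C)Oc2cc1O | intermediate
19 | (E)-3-(dimethylamino)-1-(7-hydroxy-2,2-dimethyl-2H-chromen-6-yl)prop-2-en-1-one | CN(C)/C=C/C(=O)c1cc2C=CC(C)(C)Oc2cc1O | intermediate
20 | 3-iodo-8,8-dimethyl-4H,8H-pyrano[3,2-g]chromen-4-one (3-iodochromone with the dimethylpyran fused linearly at C6/C7, oxygen on C7) | O=c1c(I)coc2cc3OC(C)(C)C=Cc3cc12 | intermediate
21 | 3-[6,8-bis(methoxymethoxy)-2,2-dimethyl-2H-chromen-5-yl]-8,8-dimethyl-4H,8H-pyrano[3,2-g]chromen-4-one (isoflavone) | O=c1c(-c2c(OCOC)cc(OCOC)c3OC(C)(C)C=Cc23)coc2cc3OC(C)(C)C=Cc3cc12 | intermediate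
22 | 3-[6,8-bis(methoxymethoxy)-2,2-dimethyl-2H-chromen-5-yl]-8,8-dimethyl-2,3-dihydro-4H,8H-pyrano[3,2-g]chromen-4-one (isoflavanone, C3 epimerising) | O=C1C(c2c(OCOC)cc(OCOC)c3OC(C)(C)C=Cc23)COc2cc3OC(C)(C)C=Cc3cc12 | intermediate
23 | (3R,4R)-3-[6,8-bis(methoxymethoxy)-2,2-dimethyl-2H-chromen-5-yl]-8,8-dimethyl-3,4-dihydro-2H,8H-pyrano[3,2-g]chromen-4-ol (cis) | O[C@H]1c2cc3C=CC(C)(C)Oc3cc2OC[C@H]1c1c(OCOC)cc(OCOC)c2OC(C)(C)C=Cc12 | intermediate
24 | 5-[(3R,4R)-4-hydroxy-8,8-dimethyl-3,4-dihydro-2H,8H-pyrano[3,2-g]chromen-3-yl]-2,2-dimethyl-2H-chromene-6,8-diol (triol) | O[C@H]1c2cc3C=CC(C)(C)Oc3cc2OC[C@H]1c1c(O)cc(O)c2OC(C)(C)C=Cc12 | intermediate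
25 | (6aR,11aR)-pterocarpan phenol: the target without the C10 prenyl group (9-OH free, C10–H, both dimethylpyran rings in place) | c1c(O)c2c(c3c1O[C@H]1c4cc5c(cc4OC[C@@H]31)OC(C)(C)C=C5)C=CC(C)(C)O2 | intermediate
26 | O9-(2-methylbut-3-yn-2-yl) ether of 25 | c1c(OC(C)(C)C#C)c2c(c3c1O[C@H]1c4cc5c(cc4OC[C@@H]31)OC(C)(C)C=C5)C=CC(C)(C)O2 | intermediate
27 | O9-(2-methylbut-3-en-2-yl) ether of 25 | c1c(OC(C)(C)C=C)c2c(c3c1O[C@H]1c4cc5c(cc4OC[C@@H]31)OC(C)(C)C=C5)C=CC(C)(C)O2 | intermediate
28 | C10-(3-methylbut-2-enyl) cyclohexa-2,4-dien-1-one, the keto tautomer of the target (C9=O, C10 sp3, configuration at C10 not defined) | CC(C)=CCC1C(=O)C2=C(C=CC(C)(C)O2)C3=C1O[C@H]1c4cc5c(cc4OC[C@@H]31)OC(C)(C)C=C5 | intermediate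
29 | Lespecyrtin E4, (6aR,11aR) | CC(C)=CCc1c(O)c2c(c3c1O[C@H]1c4cc5c(cc4OC[C@@H]31)OC(C)(C)C=C5)C=CC(C)(C)O2 | target

**Summary and risks**

Total step count: 16. Longest linear sequence: 12 steps (steps 1 to 7 and 12 to 16, from 1).

Steps most likely to fail:

Step 6. The carbonyl oxygen may add to the wrong aryne carbon, because the acetal ether on C9 pulls in the opposite sense to the triflate. The aryl anion may also expel the neighbouring triflate and open a second aryne, or the enal may react as a heterodiene (4+2) instead of through its C=O. Fallback: setting out from diol 4, condensation with 3-methylbut-2-enal 10 under ethylenediammonium diacetate catalysis in refluxing toluene should give 6,8-bis(methoxymethoxy)-2,2-dimethyl-2H-chromen-5-ol F1. This is a Knoevenagel-type condensation followed by oxa-6π electrocyclisation at the only carbon ortho to a free phenol, the one between the two hydroxy groups. Triflation of the remaining phenol (Tf2O, pyridine) comes back to the route at 14, and steps 3 to 5 are then not needed.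

Step 12. Transmetalation of the doubly ortho-substituted, electron-rich boronate may be so slow that protodeboronation and base-induced opening of the iodochromone take over. Fallback: setting out from triflate 14 and ketone 18, palladium-catalysed α-arylation of the ketone enolate (Pd(OAc)2, XPhos, excess LiHMDS to carry the phenolate, toluene, 80 °C) should give 2-[6,8-bis(methoxymethoxy)-2,2-dimethyl-2H-chromen-5-yl]-1-(7-hydroxy-2,2-dimethyl-2H-chromen-6-yl)ethan-1-one F2. Ring closure of this deoxybenzoin with N,N-dimethylformamide dimethyl acetal (one-carbon insertion and cyclisation, the classical deoxybenzoin route to isoflavones) comes back to the route at 21; steps 7, 10 and 11 are then not needed.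

Step 13. The bulky 2',6'-disubstituted aryl group may slow hydride delivery, so that reduction stalls at the isoflavanone or racemisation at C3 no longer keeps pace, which erodes enantio- and diastereoselectivity. Fallback: setting out from isoflavone 21, reduction with NaBH4 (THF/EtOH) should give 3-[6,8-bis(methoxymethoxy)-2,2-dimethyl-2H-chromen-5-yl]-8,8-dimethyl-3,4-dihydro-2H,8H-pyrano[3,2-g]chromen-4-ol as a racemic mixture of diastereomers F3. Acid treatment as in step 14 converts both diastereomers into the racemic cis-pterocarpan phenol, that is 25 together with its (6aS,11aS) enantiomer F4. Resolution by preparative HPLC on a chiral stationary phase comes back to the route at 25.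

Further compounds
F1 | step 6 | 6,8-bis(methoxymethoxy)-2,2-dimethyl-2H-chromen-5-ol | CC1(C)C=Cc2c(O1)c(OCOC)cc(OCOC)c2O
F2 | step 12 | 2-[6,8-bis(methoxymethoxy)-2,2-dimethyl-2H-chromen-5-yl]-1-(7-hydroxy-2,2-dimethyl-2H-chromen-6-yl)ethan-1-one | O=C(Cc1c(OCOC)cc(OCOC)c2OC(C)(C)C=Cc12)c1cc2C=CC(C)(C)Oc2cc1O
F3 | step 13 | 3-[6,8-bis(methoxymethoxy)-2,2-dimethyl-2H-chromen-5-yl]-8,8-dimethyl-3,4-dihydro-2H,8H-pyrano[3,2-g]chromen-4-ol, racemic mixture of cis and trans isomers | OC1c2cc3C=CC(C)(C)Oc3cc2OCC1c1c(OCOC)cc(OCOC)c2OC(C)(C)C=Cc12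
F4 | step 13 | (6aS,11aS) enantiomer of pterocarpan phenol 25 | c1c(O)c2c(c3c1O[C@@H]1c4cc5c(cc4OC[C@H]31)OC(C)(C)C=C5)C=CC(C)(C)O2
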